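**Retrosynthetic overview**
1. Both stereocentres in the SMILES work out as S. The target is therefore the monoacetate of the C2-symmetric anti-(3S,5S)-1,7-diarylheptane-3,5-diol. The two carbinol positions are homotopic, so either oxygen may carry the acetyl group. The last operation removes two phenol benzyl groups.
2. The C3 carbinol and the acetate are installed together by an Evans–Tishchenko reduction (MeCHO) of the (5S)-β-hydroxy ketone, 1,3-anti under substrate control.
3. The key C3–C4 bond comes from a visible-light Ni/HAT/photoredox union of a 3-arylpropanal (acyl radical) with a terminal (S)-epoxide, which reacts through a catalytic bromohydrin.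
4. The C6–C7 bond comes from a Cu-catalysed benzylic Grignard opening of (S)-epichlorohydrin, the only source of chirality.
5. No ring of the target is built, because both arenes are bought. The only ring made is a transient oxirane, closed in step 1 and opened in step 2.

Assumption: (S)-epichlorohydrin 1, 4-(benzyloxy)-3-methoxybenzyl chloride 2 and 3-[4-(benzyloxy)-3-methoxyphenyl]propanal 3 are bought as catalogue items.

**Step 1**
Reactants: 2 4-(benzyloxy)-3-methoxybenzyl chloride; 1 (S)-epichlorohydrin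
Product: 6 (2S)-2-{2-[4-(benzyloxy)-3-methoxyphenyl]ethyl}oxirane, via benzylic Grignard reagent 4 (not isolated), via chlorohydrin 5 (not isolated)
Conditions: Mg, 2-MeTHF, 0 °C (slow addition of 2); CuI (10 mol %), 1, −40 → 0 °C; then 5 M aq NaOH, MeOH, rt
Reagents that add atoms: none
Why: Cu(I)-catalysed Grignard opening of the epoxide at its unsubstituted CH2 (SN2) is followed by Williamson-type closure of the chlorohydrin, and because the C–O bond at the stereocentre is never broken the (S) centre of 1 is carried unchanged into 6.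

**Step 2**
Reactants: 6 (2S)-2-{2-[4-(benzyloxy)-3-methoxyphenyl]ethyl}oxirane; 3 3-[4-(benzyloxy)-3-methoxyphenyl]propanal (1.5 equiv)
Product: 8 (5S)-1,7-bis[4-(benzyloxy)-3-methoxyphenyl]-5-hydroxyheptan-3-one, via bromohydrin 7 (not isolated)
Conditions: [Ir(dF(CF3)ppy)2(dtbbpy)]PF6 (1 mol %), NiBr2·glyme/dtbbpy (10 mol %), quinuclidine (15 mol %), quinuclidine·HBr (25 mol %), LiBr (20 mol %), 1,4-dioxane–MeCN, 450 nm LEDs, 25 °C, N2
Reagents that add atoms: none
Why: Proposed new method: redox-neutral hydroacylation of an epoxide. Quinuclidinium bromide (assisted by Li+) opens the terminal epoxide by SN2 at CH2 to bromohydrin 7, leaving the C–O bond at the stereocentre untouched. Excited Ir(III) oxidises quinuclidine to its radical cation, which abstracts the weak, hydridic formyl C–H of 3 (about 89 kcal/mol) to give the acyl radical. Ni(0) inserts into the C–Br bond of 7, captures the acyl radical, and the Ni(III)(acyl)(alkyl) species reductively eliminates the C3–C4 bond, after which Ir(II) returns Ni(I) to Ni(0). The proton on quinuclidine and the released bromide open the next epoxide, so HBr is only a shuttle, no base is needed and no co-product forms. The closest known reaction types are the Ni/HAT/photoredox coupling of aldehyde C–H bonds with alkyl bromides (stoichiometric base, ether solvent, which shows that formyl C–H abstraction outruns ether α-C–H abstraction) and the halide-co-catalysed Ni coupling of epoxides with aryl halides. An epoxide serving as both alkyl partner and acid scavenger in an aldehyde C–H acylation has not been shown.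

**Step 3**
Reactants: 8 (5S)-1,7-bis[4-(benzyloxy)-3-methoxyphenyl]-5-hydroxyheptan-3-one
Product: 10 (3S,5S)-1,7-bis[4-(benzyloxy)-3-methoxyphenyl]-5-hydroxyheptan-3-yl acetate, via acetaldehyde hemiacetal 9 (not isolated)
Conditions: SmI2 (30 mol %), MeCHO (10 equiv, freshly distilled), THF, −10 °C
Reagents that add atoms: acetaldehyde, CC=O
Why: In this Evans–Tishchenko reduction the Sm(III)-bound hemiacetal 9 delivers its hydride intramolecularly to the ketone through a chair-like chelated transition state, so the existing (S) centre dictates the new 1,3-anti (S) carbinol (typically >95:5), the hemiacetal carbon becomes the acetate, and any 1,3-acyl shift is degenerate because the parent diol is C2-symmetric.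

**Step 4**
Reactants: 10 (3S,5S)-1,7-bis[4-(benzyloxy)-3-methoxyphenyl]-5-hydroxyheptan-3-yl acetate
Product: 11 (3S,5S)-5-hydroxy-1,7-bis(4-hydroxy-3-methoxyphenyl)heptan-3-yl acetate (target)
Conditions: H2 (1 atm), 10 % Pd/C, EtOAc–EtOH, rt
Reagents that add atoms: none
Why: Heterogeneous hydrogenolysis cleaves the two aryl benzyl ethers, while the alkyl acetate, the non-benzylic secondary alcohol and both stereocentres are inert.

**Compound list**
1 | (S)-epichlorohydrin, (2S)-2-(chloromethyl)oxirane | ClC[C@@H]1CO1 | starting material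
2 | 4-(benzyloxy)-3-methoxybenzyl chloride | COc1cc(CCl)ccc1OCc1ccccc1 | starting material
3 | 3-[4-(benzyloxy)-3-methoxyphenyl]propanal | COc1cc(CCC=O)ccc1OCc1ccccc1 | starting material
4 | [4-(benzyloxy)-3-methoxybenzyl]magnesium chloride | COc1cc(C[Mg]Cl)ccc1OCc1ccccc1 | intermediate
5 | (2S)-4-[4-(benzyloxy)-3-methoxyphenyl]-1-chlorobutan-2-ol (formed as its Mg alkoxide) | COc1cc(CC[C@H](O)CCl)ccc1OCc1ccccc1 | intermediate
6 | (2S)-2-{2-[4-(benzyloxy)-3-methoxyphenyl]ethyl}oxirane | COc1cc(CC[C@H]2CO2)ccc1OCc1ccccc1 | intermediate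
7 | (2S)-4-[4-(benzyloxy)-3-methoxyphenyl]-1-bromobutan-2-ol | COc1cc(CC[C@H](O)CBr)ccc1OCc1ccccc1 | intermediate
8 | (5S)-1,7-bis[4-(benzyloxy)-3-methoxyphenyl]-5-hydroxyheptan-3-one | COc1cc(CC[C@H](O)CC(=O)CCc2ccc(OCc3ccccc3)c(OC)c2)ccc1OCc1ccccc1 | intermediate
9 | acetaldehyde hemiacetal of 8 at O-5 (Sm-bound in the flask, drawn neutral, hemiacetal carbon unassigned) | COc1cc(CC[C@@H](CC(=O)CCc2ccc(OCc3ccccc3)c(OC)c2)OC(C)O)ccc1OCc1ccccc1 | intermediate
10 | (3S,5S)-1,7-bis[4-(benzyloxy)-3-methoxyphenyl]-5-hydroxyheptan-3-yl acetate | COc1cc(CC[C@H](O)C[C@H](CCc2ccc(OCc3ccccc3)c(OC)c2)OC(C)=O)ccc1OCc1ccccc1 | intermediate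
11 | (3S,5S)-5-hydroxy-1,7-bis(4-hydroxy-3-methoxyphenyl)heptan-3-yl acetate | COc1cc(CC[C@H](O)C[C@H](CCc2ccc(O)c(OC)c2)OC(C)=O)ccc1O | target

**Total step count:** 4. **Longest linear sequence:** 4 (2/1 → 6 → 8 → 10 → 11).

**Three steps most likely to fail**

Step 2 (proposed new step). There are four main risks:
- Opening of the epoxide by bromide may be too slow.
- Quinuclidine may be N-alkylated by 6 or 7.
- The β-hydroxyalkyl–nickel species may lose hydroxide to give the butenylarene.
- Hydrogen abstraction may stray to the OCH2Ph or ArCH2 positions.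

The fallback is known Corey–Seebach umpolung. It sets out from aldehyde 3, uses epoxide 6, and comes back at 8. Aldehyde 3 is treated with propane-1,3-dithiol and BF3·OEt2 (CH2Cl2, 0 °C) to give 2-{2-[4-(benzyloxy)-3-methoxyphenyl]ethyl}-1,3-dithiane F1. Lithiation (t-BuLi, THF–HMPA, −78 °C) and addition of 6 opens the epoxide at CH2 to give (2S)-4-[4-(benzyloxy)-3-methoxyphenyl]-1-(2-{2-[4-(benzyloxy)-3-methoxyphenyl]ethyl}-1,3-dithian-2-yl)butan-2-ol F2. MeI and CaCO3 in aqueous MeCN then unmask ketone 8.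

Step 1. The electron-rich benzylic Grignard 4 may suffer Wurtz homocoupling, which lowers the titre. The fallback replaces the organometallic by a Wittig olefination on a D-mannitol-derived aldehyde. It sets out from 2 and comes back at 6. Chloride 2 and PPh3 (toluene, reflux) give [4-(benzyloxy)-3-methoxybenzyl]triphenylphosphonium chloride F3. NaHMDS (THF, −78 °C) followed by (R)-2,3-O-isopropylideneglyceraldehyde gives (4S)-4-{2-[4-(benzyloxy)-3-methoxyphenyl]ethenyl}-2,2-dimethyl-1,3-dioxolane F4, an E/Z mixture whose geometry is irrelevant. Diimide (TsNHNH2, NaOAc, aq DME, reflux) saturates the alkene without touching the benzyl ether and gives (4S)-4-{2-[4-(benzyloxy)-3-methoxyphenyl]ethyl}-2,2-dimethyl-1,3-dioxolane F5. Treatment with 80 % AcOH gives (2S)-4-[4-(benzyloxy)-3-methoxyphenyl]butane-1,2-diol F6. Bu2SnO (cat.), TsCl and Et3N give (2S)-4-[4-(benzyloxy)-3-methoxyphenyl]-2-hydroxybutyl 4-methylbenzenesulfonate F7, and K2CO3 in MeOH closes it to 6.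

Step 3. Sm(III) alkoxides may trigger retro-aldol cleavage of 8, and acetaldehyde may self-condense. The fallback separates reduction from acylation. It sets out from 8 and comes back at 10. Evans–Saksena reduction (Me4NBH(OAc)3, MeCN–AcOH, −30 °C, intramolecular hydride delivery, 1,3-anti) gives (3S,5S)-1,7-bis[4-(benzyloxy)-3-methoxyphenyl]heptane-3,5-diol F8. MeC(OMe)3 with catalytic PPTS (CH2Cl2, rt) gives the cyclic orthoacetate (4S,6S)-4,6-bis{2-[4-(benzyloxy)-3-methoxyphenyl]ethyl}-2-methoxy-2-methyl-1,3-dioxane F9. Aqueous AcOH opens F9 to monoacetate 10, and either mode of opening gives the same compound because F8 is C2-symmetric.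

**Further compounds**
F1 | step 2 | 2-{2-[4-(benzyloxy)-3-methoxyphenyl]ethyl}-1,3-dithiane | COc1cc(CCC2SCCCS2)ccc1OCc1ccccc1
F2 | step 2 | (2S)-4-[4-(benzyloxy)-3-methoxyphenyl]-1-(2-{2-[4-(benzyloxy)-3-methoxyphenyl]ethyl}-1,3-dithian-2-yl)butan-2-ol | COc1cc(CC[C@H](O)CC2(CCc3ccc(OCc4ccccc4)c(OC)c3)SCCCS2)ccc1OCc1ccccc1
F3 | step 1 | [4-(benzyloxy)-3-methoxybenzyl]triphenylphosphonium chloride | COc1cc(C[P+](c2ccccc2)(c2ccccc2)c2ccccc2)ccc1OCc1ccccc1.[Cl-]
F4 | step 1 | (4S)-4-{2-[4-(benzyloxy)-3-methoxyphenyl]ethenyl}-2,2-dimethyl-1,3-dioxolane (E/Z mixture) | COc1cc(C=C[C@H]2COC(C)(C)O2)ccc1OCc1ccccc1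
F5 | step 1 | (4S)-4-{2-[4-(benzyloxy)-3-methoxyphenyl]ethyl}-2,2-dimethyl-1,3-dioxolane | COc1cc(CC[C@H]2COC(C)(C)O2)ccc1OCc1ccccc1
F6 | step 1 | (2S)-4-[4-(benzyloxy)-3-methoxyphenyl]butane-1,2-diol | COc1cc(CC[C@H](O)CO)ccc1OCc1ccccc1
F7 | step 1 | (2S)-4-[4-(benzyloxy)-3-methoxyphenyl]-2-hydroxybutyl 4-methylbenzenesulfonate | COc1cc(CC[C@H](O)COS(=O)(=O)c2ccc(C)cc2)ccc1OCc1ccccc1
F8 | step 3 | (3S,5S)-1,7-bis[4-(benzyloxy)-3-methoxyphenyl]heptane-3,5-diol | COc1cc(CC[C@H](O)C[C@@H](O)CCc2ccc(OCc3ccccc3)c(OC)c2)ccc1OCc1ccccc1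
F9 | step 3 | (4S,6S)-4,6-bis{2-[4-(benzyloxy)-3-methoxyphenyl]ethyl}-2-methoxy-2-methyl-1,3-dioxane | COc1cc(CC[C@H]2C[C@H](CCc3ccc(OCc4ccccc4)c(OC)c3)OC(C)(OC)O2)ccc1OCc1ccccc1
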